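**Retrosynthetic overview**
- Komaroviquinone ⇐ oxidative demethylation of the trimethoxyarene keto alcohol; the C7 hemiketal (oxygen bridge) then closes by itself.
- Ring B (seven-membered) ⇐ intramolecular addition of an aryllithium (from an aryl bromide) to the carbonyl of a cis-fused γ-lactone on ring A (aryl–C7 bond).
- Lactone ⇐ iodolactonisation/deiodination of a cyclohexenylacetamide (sets C10–O); C5 ⇐ Eschenmoser–Claisen rearrangement of an (R)-cyclohexenol made by CBS reduction.
- Key C–C bond C10–C20 ⇐ intermolecular aldol addition of the lithium enolate of 4,4-dimethylcyclohexanone (ring A) to a hexasubstituted bromobenzaldehyde (ring C), then dehydration and exo→endo isomerisation.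
- Aldehyde ⇐ 1,2,4-trimethoxybenzene (lithiation/acetone, ionic hydrogenation, bromination, formylation). Ring order: C and A are bought, the temporary lactone follows, then ring B with the oxygen bridge.

Assumption: atom labels C1–C20 follow icetexane numbering (C10 = carbon bearing the bridge oxygen and the benzylic C20H2; C5 = ring-fusion CH; C7 = hemiketal carbon). Ar = 2-bromo-4-isopropyl-3,5,6-trimethoxyphenyl. Compound 22 is drawn as the open hydroxy ketone although it may equilibrate with its bridged lactol.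

**Step 1**
Reactants: 1 1,2,4-trimethoxybenzene
Product: 3 2-(2,3,6-trimethoxyphenyl)propan-2-ol, via aryllithium 2 (not isolated)
Conditions: n-BuLi, THF, 0 °C → rt; acetone, −78 °C → rt; then H2O
Reagents that add atoms: acetone CC(C)=O
Why: Directed ortho-lithiation removes the ring hydrogen flanked by two methoxy groups, and 1,2-addition of the aryllithium to acetone gives the tertiary benzylic alcohol.

**Step 2**
Reactants: 3 2-(2,3,6-trimethoxyphenyl)propan-2-ol
Product: 4 2-isopropyl-1,3,4-trimethoxybenzene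
Conditions: Et3SiH, CF3CO2H, CH2Cl2, 0 °C → rt
Reagents that add atoms: none
Why: Ionic hydrogenation: the acid ionises the tertiary benzylic alcohol to a cation stabilised by two ortho-methoxy groups and the silane delivers hydride.

**Step 3**
Reactants: 4 2-isopropyl-1,3,4-trimethoxybenzene
Product: 5 1-bromo-3-isopropyl-2,4,5-trimethoxybenzene
Conditions: N-bromosuccinimide, MeCN, 0 °C → rt
Reagents that add atoms: N-bromosuccinimide O=C1CCC(=O)N1Br
Why: Electrophilic aromatic bromination goes to the free position that is ortho and para to methoxy groups, not to the one para to isopropyl.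

**Step 4**
Reactants: 5 1-bromo-3-isopropyl-2,4,5-trimethoxybenzene
Product: 7 2-bromo-4-isopropyl-3,5,6-trimethoxybenzaldehyde, via chloro(methoxy)methyl arene 6 (not isolated)
Conditions: Cl2CHOMe, TiCl4, CH2Cl2, −78 → 0 °C; then ice/H2O
Reagents that add atoms: dichloromethyl methyl ether COC(Cl)Cl; water O
Why: Rieche formylation (Friedel–Crafts type) can only hit the last free ring position, which is activated by an ortho-methoxy and a para-alkyl group, and hydrolysis of the α-chloro ether gives the aldehyde.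

**Step 5**
Reactants: 7 2-bromo-4-isopropyl-3,5,6-trimethoxybenzaldehyde; 8 4,4-dimethylcyclohexanone
Product: 10 2-[Ar(hydroxy)methyl]-4,4-dimethylcyclohexan-1-one (racemic diastereomer mixture), via lithium enolate 9 (not isolated)
Conditions: LiN(iPr)2, THF, −78 °C (8 first); then 7, −78 °C; AcOH quench
Reagents that add atoms: none
Why: Directed crossed aldol addition of the preformed enolate of the symmetrical ketone to the non-enolisable aldehyde forms the C10–C20 bond; the two new stereocentres are unselective and are erased in steps 6 and 7.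

**Step 6**
Reactants: 10 2-[Ar(hydroxy)methyl]-4,4-dimethylcyclohexan-1-one
Product: 12 (E)-2-(Ar-methylidene)-4,4-dimethylcyclohexan-1-one, via mesylate 11 (not isolated)
Conditions: MsCl, Et3N, CH2Cl2, 0 °C; then DBU, rt
Reagents that add atoms: none
Why: Mesylation followed by E1cB elimination of the β-mesyloxy ketone gives the conjugated exocyclic enone (E favoured; the geometry is irrelevant after step 7).

**Step 7**
Reactants: 12 (E)-2-(Ar-methylidene)-4,4-dimethylcyclohexan-1-one
Product: 13 2-(Ar-methyl)-4,4-dimethylcyclohex-2-en-1-one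
Conditions: RhCl3·3H2O (5 mol %), EtOH, reflux
Reagents that add atoms: none
Why: Rhodium hydride alkene isomerisation moves the double bond into the ring, since the endocyclic enone is more stable (the doubly ortho-substituted aryl cannot conjugate) and the gem-dimethyl carbon blocks further migration.

**Step 8**
Reactants: 13 2-(Ar-methyl)-4,4-dimethylcyclohex-2-en-1-one
Product: 14 (R)-2-(Ar-methyl)-4,4-dimethylcyclohex-2-en-1-ol
Conditions: (S)-1-methyl-3,3-diphenyltetrahydro-1H,3H-pyrrolo[1,2-c][1,3,2]oxazaborole (20 mol %), BH3·SMe2, THF, −20 °C; then H2O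
Reagents that add atoms: none
Why: Corey–Bakshi–Shibata reduction: the α-substituted vinyl arm is the large group, so the (S)-catalyst delivers hydride in a 1,2-sense to give the (R)-allylic alcohol (ee can be raised later by recrystallising 18).

**Step 9**
Reactants: 14 (R)-2-(Ar-methyl)-4,4-dimethylcyclohex-2-en-1-ol
Product: 16 2-[(1S)-2-(Ar-methyl)-6,6-dimethylcyclohex-2-en-1-yl]-N,N-dimethylacetamide, via ketene N,O-acetal 15 (not isolated)
Conditions: MeC(OMe)2NMe2, xylene, 140 °C, MeOH distilled off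
Reagents that add atoms: N,N-dimethylacetamide dimethyl acetal CC(OC)(OC)N(C)C
Why: Eschenmoser–Claisen [3,3]-sigmatropic rearrangement transfers the side chain suprafacially to C5 on the face that carried the C–O bond, setting (S)-C5 and moving the alkene to C1=C10.

**Step 10**
Reactants: 16 2-[(1S)-2-(Ar-methyl)-6,6-dimethylcyclohex-2-en-1-yl]-N,N-dimethylacetamide
Product: 18 (3aS,7S,7aS)-7a-(Ar-methyl)-7-iodo-4,4-dimethylhexahydro-1-benzofuran-2(3H)-one (cis-fused; iodine trans to the ring oxygen), via iminium ether iodide 17 (not isolated)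
Conditions: I2, THF/H2O (1:1), rt, dark; then aq NaHCO3/Na2S2O3
Reagents that add atoms: iodine II; water O
Why: Iodolactonisation (5-exo, Markovnikov): the amide oxygen attacks the more substituted alkene carbon C10 from the face of its tether, anti to the iodonium, which forces the C10–O bond cis to the C5 side chain; water hydrolyses the iminium ether to the lactone.

**Step 11**
Reactants: 18 (3aS,7S,7aS)-7a-(Ar-methyl)-7-iodo-4,4-dimethylhexahydro-1-benzofuran-2(3H)-one
Product: 19 (3aS,7aS)-7a-(Ar-methyl)-4,4-dimethylhexahydro-1-benzofuran-2(3H)-one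
Conditions: Bu3SnH (1.1 equiv), Et3B (0.2 equiv), trace air, toluene, 0 °C → rt
Reagents that add atoms: none
Why: Radical-chain dehalogenation: the stannyl radical abstracts the secondary alkyl iodine far faster than the aryl bromine at this temperature, and C5 and C10 are untouched.

**Step 12**
Reactants: 19 (3aS,7aS)-7a-(Ar-methyl)-4,4-dimethylhexahydro-1-benzofuran-2(3H)-one
Product: 22 (4aS,11aS)-4a-hydroxy-8-isopropyl-6,7,9-trimethoxy-1,1-dimethyl-1,2,3,4,4a,5,11,11a-octahydro-10H-dibenzo[a,d][7]annulen-10-one, via aryllithium 20 (not isolated), via lithium lactolate 21 (not isolated)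
Conditions: t-BuLi (2.05 equiv), THF/Et2O, −100 °C → −40 °C; then H2O
Reagents that add atoms: none
Why: Parham cyclisation: bromine–lithium exchange outruns attack of t-BuLi on the lactone, the aryllithium adds intramolecularly to the lactone carbonyl to close ring B, and the stable tetrahedral lactolate prevents over-addition.

**Step 13**
Reactants: 22 the trimethoxyarene keto alcohol of step 12
Product: 24 komaroviquinone (5S,7S,10S), via open quinone keto alcohol 23 (not isolated)
Conditions: (NH4)2Ce(NO3)6 (2.5 equiv), MeCN/H2O (2:1), 0 °C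
Reagents that add atoms: water O
Why: Oxidative demethylation of the para-dimethoxy pair by tetravalent cerium gives the 2-methoxy-1,4-benzoquinone, whose electron-poor C7 ketone closes with the 10-OH to the hemiketal, the C7 configuration being dictated by the bridge.

**Compound list**
1 | 1,2,4-trimethoxybenzene | COc1ccc(OC)c(OC)c1 | starting material
2 | (2,3,6-trimethoxyphenyl)lithium | [Li]c1c(OC)ccc(OC)c1OC | intermediate
3 | 2-(2,3,6-trimethoxyphenyl)propan-2-ol | CC(C)(O)c1c(OC)ccc(OC)c1OC | intermediate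
4 | 2-isopropyl-1,3,4-trimethoxybenzene | CC(C)c1c(OC)ccc(OC)c1OC | intermediate
5 | 1-bromo-3-isopropyl-2,4,5-trimethoxybenzene | CC(C)c1c(OC)c(Br)cc(OC)c1OC | intermediate
6 | 2-bromo-1-[chloro(methoxy)methyl]-4-isopropyl-3,5,6-trimethoxybenzene | COC(Cl)c1c(Br)c(OC)c(C(C)C)c(OC)c1OC | intermediate
7 | 2-bromo-4-isopropyl-3,5,6-trimethoxybenzaldehyde | O=Cc1c(Br)c(OC)c(C(C)C)c(OC)c1OC | intermediate
8 | 4,4-dimethylcyclohexanone | CC1(C)CCC(=O)CC1 | starting material
9 | lithium 4,4-dimethylcyclohex-1-en-1-olate | [Li]OC1=CCC(C)(C)CC1 | intermediate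
10 | 2-[(2-bromo-4-isopropyl-3,5,6-trimethoxyphenyl)(hydroxy)methyl]-4,4-dimethylcyclohexan-1-one, racemic diastereomer mixture | O=C1CCC(C)(C)CC1C(O)c1c(Br)c(OC)c(C(C)C)c(OC)c1OC | intermediate
11 | methanesulfonate of 10 | O=C1CCC(C)(C)CC1C(OS(C)(=O)=O)c1c(Br)c(OC)c(C(C)C)c(OC)c1OC | intermediate
12 | (E)-2-[(2-bromo-4-isopropyl-3,5,6-trimethoxyphenyl)methylidene]-4,4-dimethylcyclohexan-1-one | Brc1c(OC)c(C(C)C)c(OC)c(OC)c1/C=C2\CC(C)(C)CCC2=O | intermediate
13 | 2-[(2-bromo-4-isopropyl-3,5,6-trimethoxyphenyl)methyl]-4,4-dimethylcyclohex-2-en-1-one | O=C1CCC(C)(C)C=C1Cc1c(Br)c(OC)c(C(C)C)c(OC)c1OC | intermediate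
14 | (R)-2-[(2-bromo-4-isopropyl-3,5,6-trimethoxyphenyl)methyl]-4,4-dimethylcyclohex-2-en-1-ol | O[C@@H]1CCC(C)(C)C=C1Cc1c(Br)c(OC)c(C(C)C)c(OC)c1OC | intermediate
15 | 1-{[(R)-2-(Ar-methyl)-4,4-dimethylcyclohex-2-en-1-yl]oxy}-N,N-dimethylethen-1-amine (ketene N,O-acetal) | C=C(N(C)C)O[C@@H]1CCC(C)(C)C=C1Cc1c(Br)c(OC)c(C(C)C)c(OC)c1OC | intermediate
16 | 2-[(1S)-2-(Ar-methyl)-6,6-dimethylcyclohex-2-en-1-yl]-N,N-dimethylacetamide | CN(C)C(=O)C[C@@H]1C(Cc2c(Br)c(OC)c(C(C)C)c(OC)c2OC)=CCCC1(C)C | intermediate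
17 | N-[(3aS,7S,7aS)-7a-(Ar-methyl)-7-iodo-4,4-dimethylhexahydro-1-benzofuran-2(3H)-ylidene]-N-methylmethanaminium iodide | C[N+](C)=C1C[C@H]2C(C)(C)CC[C@H](I)[C@@]2(Cc3c(Br)c(OC)c(C(C)C)c(OC)c3OC)O1.[I-] | intermediate
18 | (3aS,7S,7aS)-7a-(Ar-methyl)-7-iodo-4,4-dimethylhexahydro-1-benzofuran-2(3H)-one | O=C1C[C@H]2C(C)(C)CC[C@H](I)[C@@]2(Cc3c(Br)c(OC)c(C(C)C)c(OC)c3OC)O1 | intermediate
19 | (3aS,7aS)-7a-(Ar-methyl)-4,4-dimethylhexahydro-1-benzofuran-2(3H)-one | O=C1C[C@H]2C(C)(C)CCC[C@@]2(Cc3c(Br)c(OC)c(C(C)C)c(OC)c3OC)O1 | intermediate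
20 | aryllithium of 19 (lithium in place of bromine) | O=C1C[C@H]2C(C)(C)CCC[C@@]2(Cc3c([Li])c(OC)c(C(C)C)c(OC)c3OC)O1 | intermediate
21 | lithium salt of the bridged 7,10-epoxy lactol (trimethoxyarene analogue of the target, O–Li on C7), (5S,7S,10S) | COc1c(C(C)C)c(OC)c2c(c1OC)C[C@@]13CCCC(C)(C)[C@@H]1C[C@]2(O[Li])O3 | intermediate
22 | (4aS,11aS)-4a-hydroxy-8-isopropyl-6,7,9-trimethoxy-1,1-dimethyl-1,2,3,4,4a,5,11,11a-octahydro-10H-dibenzo[a,d][7]annulen-10-one | O=C1C[C@H]2C(C)(C)CCC[C@]2(O)Cc3c(OC)c(OC)c(C(C)C)c(OC)c13 | intermediate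
23 | open quinone keto alcohol (5S,10S): 10-hydroxy-7-oxo form of the target | COC1=C(C(C)C)C(=O)C2=C(C[C@@]3(O)CCCC(C)(C)[C@@H]3CC2=O)C1=O | intermediate
24 | komaroviquinone (5S,7S,10S) | COC1=C(C(C)C)C(=O)C2=C(C[C@@]34CCCC(C)(C)[C@@H]3C[C@]2(O)O4)C1=O | target

**Totals**
Total step count: 13. Longest linear sequence: 13 steps (1 → 24); ketone 8 enters at step 5.

**Three steps most likely to fail**

Step 12 (Parham closure onto the lactone; risks are enolisation of the lactone and the strain of forming the bridged lactolate). The fallback sets out from 19 and comes back at 22. The lactone is opened with MeNH(OMe)·HCl/AlMe3 in CH2Cl2 to 2-[(1S,2S)-2-(Ar-methyl)-2-hydroxy-6,6-dimethylcyclohexyl]-N-methoxy-N-methylacetamide F4. The tertiary alcohol is silylated at once with Et3SiOTf/2,6-lutidine to give its triethylsilyl ether F5. t-BuLi in THF at −78 °C gives the aryllithium of the silyl ether F6, which closes onto the open-chain Weinreb amide to the chelated tetrahedral lithium adduct F7. Work-up releases (4aS,11aS)-8-isopropyl-6,7,9-trimethoxy-1,1-dimethyl-4a-[(triethylsilyl)oxy]-1,2,3,4,4a,5,11,11a-octahydro-10H-dibenzo[a,d][7]annulen-10-one F8, and Bu4NF in THF removes the silyl group to give 22.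

Step 7 (exo→endo isomerisation of a hindered trisubstituted enone). The fallback sets out from 12 and comes back at 13. Conjugate hydrosilylation of 12 with PhMe2SiH and catalytic [(Ph3P)CuH]6 in toluene gives the regiodefined tetrasubstituted silyl enol ether {[2-(Ar-methyl)-4,4-dimethylcyclohex-1-en-1-yl]oxy}dimethyl(phenyl)silane F3. Saegusa–Ito oxidation with Pd(OAc)2 in MeCN at rt then removes a hydrogen from the ring CH2 next to the gem-dimethyl carbon and gives 13; any 12 re-formed by elimination toward the benzylic CH2 is recycled.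

Step 4 (formylation at a position flanked by bromine and methoxy; risks are ipso attack and demethylation by the Lewis acid). The fallback sets out from 5 and comes back at 7. Instead of electrophilic substitution, the only ring hydrogen of 5 is removed with lithium 2,2,6,6-tetramethylpiperidide in THF at −78 °C (directed ortho-metalation between Br and OMe, kept cold to avoid aryne formation) to give (2-bromo-4-isopropyl-3,5,6-trimethoxyphenyl)lithium F1. DMF converts it to lithium (2-bromo-4-isopropyl-3,5,6-trimethoxyphenyl)(dimethylamino)methanolate F2, which collapses to 7 on aqueous acid work-up.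

Further compounds
F1 | step 4 | (2-bromo-4-isopropyl-3,5,6-trimethoxyphenyl)lithium | [Li]c1c(Br)c(OC)c(C(C)C)c(OC)c1OC
F2 | step 4 | lithium (2-bromo-4-isopropyl-3,5,6-trimethoxyphenyl)(dimethylamino)methanolate | CN(C)C(O[Li])c1c(Br)c(OC)c(C(C)C)c(OC)c1OC
F3 | step 7 | {[2-(Ar-methyl)-4,4-dimethylcyclohex-1-en-1-yl]oxy}dimethyl(phenyl)silane | C[Si](C)(OC1=C(Cc2c(Br)c(OC)c(C(C)C)c(OC)c2OC)CC(C)(C)CC1)c1ccccc1
F4 | step 12 | 2-[(1S,2S)-2-(Ar-methyl)-2-hydroxy-6,6-dimethylcyclohexyl]-N-methoxy-N-methylacetamide | CON(C)C(=O)C[C@H]1C(C)(C)CCC[C@]1(O)Cc1c(Br)c(OC)c(C(C)C)c(OC)c1OC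
F5 | step 12 | triethylsilyl ether of F4 | CON(C)C(=O)C[C@H]1C(C)(C)CCC[C@]1(O[Si](CC)(CC)CC)Cc1c(Br)c(OC)c(C(C)C)c(OC)c1OC
F6 | step 12 | aryllithium of F5 (lithium in place of bromine) | CON(C)C(=O)C[C@H]1C(C)(C)CCC[C@]1(O[Si](CC)(CC)CC)Cc1c([Li])c(OC)c(C(C)C)c(OC)c1OC
F7 | step 12 | cyclised tetrahedral lithium N-methoxy-N-methyl hemiaminal alkoxide | CON(C)C1(O[Li])C[C@H]2C(C)(C)CCC[C@]2(O[Si](CC)(CC)CC)Cc3c(OC)c(OC)c(C(C)C)c(OC)c13
F8 | step 12 | (4aS,11aS)-8-isopropyl-6,7,9-trimethoxy-1,1-dimethyl-4a-[(triethylsilyl)oxy]-1,2,3,4,4a,5,11,11a-octahydro-10H-dibenzo[a,d][7]annulen-10-one | O=C1C[C@H]2C(C)(C)CCC[C@]2(O[Si](CC)(CC)CC)Cc3c(OC)c(OC)c(C(C)C)c(OC)c13
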